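The flavanone ring C is cut at O1–C2 and C3–C4. O1 and C4 are bonded to the adjacent ring A carbons C8a and C4a, which is the oxygen/exocyclic-carbon pattern of an ortho-quinone methide, and C2/C3 with their trans aryl groups correspond to the two carbons of an (E)-stilbene. A single chiral-acid-catalysed hetero-Diels–Alder reaction therefore makes both bonds, ring C and both stereocentres. The partners are 3,5-bis(benzyloxy)-2-(hydroxymethyl)phenol and a stilbene that already carries the complete flavone. The ring B oxygen next to the alkene is masked as a benzyl carbonate, so that C4 oxidation and one hydrogenolysis finish the synthesis with no basic step on the flavanone.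

Key step: step 8

Assumption: the sense of induction of the chiral phosphoric acid cannot be predicted with confidence. The enantiomer of TRIP, 3,3'-bis(2,4,6-triisopropylphenyl)-1,1'-binaphthyl-2,2'-diyl hydrogen phosphate, that furnishes the (2S,3R)-chroman is to be used.

Assumption: 2',6'-dihydroxy-4'-methoxyacetophenone and 4-(benzyloxy)styrene are taken as purchased compounds.

Step 1
Reactants: 1 1-(2,6-dihydroxy-4-methoxyphenyl)ethan-1-one (2',6'-dihydroxy-4'-methoxyacetophenone)
Product: 2 1-[2-(benzyloxy)-6-hydroxy-4-methoxyphenyl]ethan-1-one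
Conditions: BnBr (1.05 equiv), K2CO3, acetone, reflux
Reagents that add atoms: benzyl bromide, BrCc1ccccc1
Why: Williamson ether synthesis; once one hydroxyl is benzylated the other is held in a hydrogen bond to the acetyl carbonyl and reacts far more slowly, so mono-alkylation should dominate with one equivalent of bromide.

Step 2
Reactants: 2 1-[2-(benzyloxy)-6-hydroxy-4-methoxyphenyl]ethan-1-one; 3 4-hydroxy-3-iodobenzaldehyde
Product: 4 (E)-1-[2-(benzyloxy)-6-hydroxy-4-methoxyphenyl]-3-(4-hydroxy-3-iodophenyl)prop-2-en-1-one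
Conditions: KOH (50% aq, 10 equiv), EtOH, rt to 40 °C; then 1 M HCl
Reagents that add atoms: none
Why: Claisen–Schmidt condensation (aldol addition, then E1cB dehydration) should give the E-enone, and because the aldehyde reacts as its less electrophilic phenoxide, excess hydroxide and a long reaction time are planned.

Step 3
Reactants: 4 (E)-1-[2-(benzyloxy)-6-hydroxy-4-methoxyphenyl]-3-(4-hydroxy-3-iodophenyl)prop-2-en-1-one
Product: 5 5-(benzyloxy)-2-(4-hydroxy-3-iodophenyl)-7-methoxy-4H-chromen-4-one
Conditions: I2 (10 mol%), DMSO, 130 °C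
Reagents that add atoms: none
Why: Iodine-catalysed oxidative cyclisation of a 2'-hydroxychalcone in DMSO, the standard flavone synthesis, should close the pyranone through the free hydroxyl while DMSO acts as terminal oxidant, and the catalytic amount of I2 limits ring iodination.

Step 4
Reactants: 5 5-(benzyloxy)-2-(4-hydroxy-3-iodophenyl)-7-methoxy-4H-chromen-4-one; 6 1-(benzyloxy)-4-ethenylbenzene (4-(benzyloxy)styrene)
Product: 7 5-(benzyloxy)-2-{3-[(E)-2-(4-benzyloxyphenyl)ethenyl]-4-hydroxyphenyl}-7-methoxy-4H-chromen-4-one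
Conditions: Pd(OAc)2 (5 mol%), P(o-tol)3 (10 mol%), Et3N, DMF, 100 °C
Reagents that add atoms: none
Why: Mizoroki–Heck reaction; oxidative addition of the aryl iodide to zerovalent palladium, syn insertion of the styrene at its terminal carbon and syn β-hydride elimination should give the E-stilbene, and free 2-iodophenols are competent partners.

Step 5
Reactants: 7 5-(benzyloxy)-2-{3-[(E)-2-(4-benzyloxyphenyl)ethenyl]-4-hydroxyphenyl}-7-methoxy-4H-chromen-4-one
Product: 8 benzyl 4-[5-(benzyloxy)-7-methoxy-4-oxo-4H-chromen-2-yl]-2-[(E)-2-(4-benzyloxyphenyl)ethenyl]phenyl carbonate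
Conditions: CbzCl, Et3N, CH2Cl2, 0 °C to rt
Reagents that add atoms: benzyl chloroformate, O=C(Cl)OCc1ccccc1
Why: Acylation of the only free phenol with a chloroformate should give the aryl benzyl carbonate, which makes ring B a poor cation-stabilising group for the key step, withstands acid and oxidants, and is removed later by hydrogenolysis so that no base ever meets the flavanone.

Step 6
Reactants: 9 2,4,6-trihydroxybenzaldehyde
Product: 10 2,4-bis(benzyloxy)-6-hydroxybenzaldehyde
Conditions: BnBr (2.1 equiv), K2CO3, DMF, rt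
Reagents that add atoms: benzyl bromide, BrCc1ccccc1
Why: Williamson ether synthesis; the 4-hydroxyl and one 2-hydroxyl are alkylated while the last hydroxyl, hydrogen-bonded to the formyl group, should stay free when about two equivalents of bromide are used.

Step 7
Reactants: 10 2,4-bis(benzyloxy)-6-hydroxybenzaldehyde
Product: 11 3,5-bis(benzyloxy)-2-(hydroxymethyl)phenol
Conditions: NaBH4, THF/MeOH, 0 °C; aq NH4Cl quench; used at once without chromatography
Reagents that add atoms: none
Why: Borohydride reduction of the aldehyde at low temperature with a neutral quench should give the salicyl alcohol, which is electron-rich and acid-sensitive and is therefore carried forward immediately.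

Step 8
Reactants: 11 3,5-bis(benzyloxy)-2-(hydroxymethyl)phenol; 8 benzyl 4-[5-(benzyloxy)-7-methoxy-4-oxo-4H-chromen-2-yl]-2-[(E)-2-(4-benzyloxyphenyl)ethenyl]phenyl carbonate
Product: 13 benzyl 2-[(2S,3R)-5,7-bis(benzyloxy)-2-(4-benzyloxyphenyl)-3,4-dihydro-2H-chromen-3-yl]-4-[5-(benzyloxy)-7-methoxy-4-oxo-4H-chromen-2-yl]phenyl carbonate, via ortho-quinone methide 12 (not isolated)
Conditions: TRIP (10 mol%, enantiomer chosen for the configuration of 13), 5 Å MS, CH2Cl2, −20 °C to rt; 11 (2 equiv) added over 6 h
Reagents that add atoms: none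
Why: Proposed new method: the acid dehydrates 11 to the ortho-quinone methide 12, which stays hydrogen-bonded to the chiral phosphate as a 2,4,6-trioxygenated benzylic cation equivalent and adds to the stilbene in an asynchronous inverse-demand [4+2] process, the methide carbon bonding first to the alkene carbon attached to ring B and the oxygen then closing onto the developing 4-benzyloxybenzylic cation. The closest known reaction type is the chiral phosphoric acid catalysed oxa-Diels–Alder reaction of in situ ortho-quinone methides with electron-rich styrenes and 1-arylpropenes; a methide unsubstituted at its exocyclic carbon combined with a 1,2-diarylethene that offers no hydrogen-bond donor is not covered by it. Ring C closes as a six-membered pyran by [4+2] cycloaddition of the O=C–C=CH2 unit of 12 with the alkene, forming O1–C2 and C3–C4. The trans relation of C2 and C3 follows from the E geometry through suprafacial addition, and the absolute configuration (2S,3R) must come from the phosphate, which has to fix both the open face of the bound methide and the orientation of the stilbene in its pocket. The step needs regio-, chemo- and facial selectivity: the para-benzyloxy donor set against the carbonate- and chromone-deactivated ring B directs the oxygen to the future C2, slow addition of 11 keeps the methide dilute so that Friedel–Crafts self-alkylation of the electron-rich ring A is held back, and the mild acid should leave the acid-labile C2–O1 bond of 13 intact.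

Step 9
Reactants: 13 benzyl 2-[(2S,3R)-5,7-bis(benzyloxy)-2-(4-benzyloxyphenyl)-3,4-dihydro-2H-chromen-3-yl]-4-[5-(benzyloxy)-7-methoxy-4-oxo-4H-chromen-2-yl]phenyl carbonate
Product: 14 benzyl 2-[(2S,3S)-5,7-bis(benzyloxy)-2-(4-benzyloxyphenyl)-4-hydroxy-3,4-dihydro-2H-chromen-3-yl]-4-[5-(benzyloxy)-7-methoxy-4-oxo-4H-chromen-2-yl]phenyl carbonate (both C4 epimers; C2 and C3 arranged as in 13, the C3 descriptor changes only formally)
Conditions: DDQ (1.5 equiv), CH2Cl2/H2O (10:1), 0 °C to rt
Reagents that add atoms: water, O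
Why: Benzylic C–H oxidation by DDQ, known for 5,7-dialkoxyflavans; hydride abstraction from C4 should give a cation stabilised by O1 and the two benzyloxy groups of ring A that water captures, and the new C4 centre needs no control because it is oxidised in the next step.

Step 10
Reactants: 14 benzyl 2-[(2S,3S)-5,7-bis(benzyloxy)-2-(4-benzyloxyphenyl)-4-hydroxy-3,4-dihydro-2H-chromen-3-yl]-4-[5-(benzyloxy)-7-methoxy-4-oxo-4H-chromen-2-yl]phenyl carbonate
Product: 15 benzyl 2-[(2S,3R)-5,7-bis(benzyloxy)-2-(4-benzyloxyphenyl)-4-oxo-3,4-dihydro-2H-chromen-3-yl]-4-[5-(benzyloxy)-7-methoxy-4-oxo-4H-chromen-2-yl]phenyl carbonate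
Conditions: DMP, NaHCO3, CH2Cl2, 0 °C to rt
Reagents that add atoms: none
Why: Dess–Martin oxidation of the secondary benzylic alcohol under buffered, base-free conditions should give the ketone without opening ring C, and C3, now enolisable, already has the preferred trans diequatorial arrangement.

Step 11
Reactants: 15 benzyl 2-[(2S,3R)-5,7-bis(benzyloxy)-2-(4-benzyloxyphenyl)-4-oxo-3,4-dihydro-2H-chromen-3-yl]-4-[5-(benzyloxy)-7-methoxy-4-oxo-4H-chromen-2-yl]phenyl carbonate
Product: 16 (2S,3R)-5,7-dihydroxy-3-[2-hydroxy-5-(5-hydroxy-7-methoxy-4-oxo-4H-chromen-2-yl)phenyl]-2-(4-hydroxyphenyl)-2,3-dihydro-4H-chromen-4-one (target)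
Conditions: H2 (1 atm), 10% Pd/C, THF/MeOH, rt
Reagents that add atoms: none
Why: Catalytic hydrogenolysis should cleave the four benzyl ethers and the benzyl carbonate (as toluene and CO2) under neutral conditions that neither enolise C3 nor open the flavanone, while the chromone double bond and the aryl ketone are known to survive mild debenzylation.

Compound list
1 | 1-(2,6-dihydroxy-4-methoxyphenyl)ethan-1-one | CC(=O)c1c(O)cc(OC)cc1O | starting material
2 | 1-[2-(benzyloxy)-6-hydroxy-4-methoxyphenyl]ethan-1-one | CC(=O)c1c(O)cc(OC)cc1OCc1ccccc1 | intermediate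
3 | 4-hydroxy-3-iodobenzaldehyde | O=Cc1ccc(O)c(I)c1 | starting material
4 | (E)-1-[2-(benzyloxy)-6-hydroxy-4-methoxyphenyl]-3-(4-hydroxy-3-iodophenyl)prop-2-en-1-one | COc1cc(O)c(C(=O)/C=C/c2ccc(O)c(I)c2)c(OCc2ccccc2)c1 | intermediate
5 | 5-(benzyloxy)-2-(4-hydroxy-3-iodophenyl)-7-methoxy-4H-chromen-4-one | COc1cc(OCc2ccccc2)c2c(=O)cc(-c3ccc(O)c(I)c3)oc2c1 | intermediate
6 | 1-(benzyloxy)-4-ethenylbenzene | C=Cc1ccc(OCc2ccccc2)cc1 | starting material
7 | 5-(benzyloxy)-2-{3-[(E)-2-(4-benzyloxyphenyl)ethenyl]-4-hydroxyphenyl}-7-methoxy-4H-chromen-4-one | COc1cc(OCc2ccccc2)c2c(=O)cc(-c3ccc(O)c(/C=C/c4ccc(OCc5ccccc5)cc4)c3)oc2c1 | intermediate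
8 | benzyl 4-[5-(benzyloxy)-7-methoxy-4-oxo-4H-chromen-2-yl]-2-[(E)-2-(4-benzyloxyphenyl)ethenyl]phenyl carbonate | COc1cc(OCc2ccccc2)c2c(=O)cc(-c3ccc(OC(=O)OCc4ccccc4)c(/C=C/c4ccc(OCc5ccccc5)cc4)c3)oc2c1 | intermediate
9 | 2,4,6-trihydroxybenzaldehyde | O=Cc1c(O)cc(O)cc1O | starting material
10 | 2,4-bis(benzyloxy)-6-hydroxybenzaldehyde | O=Cc1c(O)cc(OCc2ccccc2)cc1OCc1ccccc1 | intermediate
11 | 3,5-bis(benzyloxy)-2-(hydroxymethyl)phenol | OCc1c(O)cc(OCc2ccccc2)cc1OCc1ccccc1 | intermediate
12 | 3,5-bis(benzyloxy)-6-methylidenecyclohexa-2,4-dien-1-one (ortho-quinone methide, not isolated) | C=C1C(=O)C=C(OCc2ccccc2)C=C1OCc1ccccc1 | intermediate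
13 | benzyl 2-[(2S,3R)-5,7-bis(benzyloxy)-2-(4-benzyloxyphenyl)-3,4-dihydro-2H-chromen-3-yl]-4-[5-(benzyloxy)-7-methoxy-4-oxo-4H-chromen-2-yl]phenyl carbonate | COc1cc(OCc2ccccc2)c2c(=O)cc(-c3ccc(OC(=O)OCc4ccccc4)c([C@H]4Cc5c(OCc6ccccc6)cc(OCc6ccccc6)cc5O[C@@H]4c4ccc(OCc5ccccc5)cc4)c3)oc2c1 | intermediate
14 | benzyl 2-[(2S,3S)-5,7-bis(benzyloxy)-2-(4-benzyloxyphenyl)-4-hydroxy-3,4-dihydro-2H-chromen-3-yl]-4-[5-(benzyloxy)-7-methoxy-4-oxo-4H-chromen-2-yl]phenyl carbonate, both C4 epimers | COc1cc(OCc2ccccc2)c2c(=O)cc(-c3ccc(OC(=O)OCc4ccccc4)c([C@H]4C(O)c5c(OCc6ccccc6)cc(OCc6ccccc6)cc5O[C@@H]4c4ccc(OCc5ccccc5)cc4)c3)oc2c1 | intermediate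
15 | benzyl 2-[(2S,3R)-5,7-bis(benzyloxy)-2-(4-benzyloxyphenyl)-4-oxo-3,4-dihydro-2H-chromen-3-yl]-4-[5-(benzyloxy)-7-methoxy-4-oxo-4H-chromen-2-yl]phenyl carbonate | COc1cc(OCc2ccccc2)c2c(=O)cc(-c3ccc(OC(=O)OCc4ccccc4)c([C@H]4C(=O)c5c(OCc6ccccc6)cc(OCc6ccccc6)cc5O[C@@H]4c4ccc(OCc5ccccc5)cc4)c3)oc2c1 | intermediate
16 | (2S,3R)-5,7-dihydroxy-3-[2-hydroxy-5-(5-hydroxy-7-methoxy-4-oxo-4H-chromen-2-yl)phenyl]-2-(4-hydroxyphenyl)-2,3-dihydro-4H-chromen-4-one | COc1cc(O)c2c(=O)cc(-c3ccc(O)c([C@H]4C(=O)c5c(O)cc(O)cc5O[C@@H]4c4ccc(O)cc4)c3)oc2c1 | target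

Total steps: 11. Longest linear sequence: 9 steps (steps 1–5, then 8–11).

Steps most likely to fail

Step 8. Three processes may go wrong. Facial discrimination may be poor, because the stilbene gives the catalyst no hydrogen-bond handle. The methide may be consumed by Friedel–Crafts alkylation of the electron-rich rings of 11 or 13. The acid may be tied up by the basic chromone carbonyl. The fallback uses known chemistry and sets out from 8 and 11. The cycloaddition is run without asymmetric induction, with diphenyl hydrogen phosphate (10 mol%) in CH2Cl2 or simply by heating in toluene, which is the established achiral-acid or thermal hetero-Diels–Alder mode of ortho-quinone methides with aryl alkenes. The E alkene should still give only the 2,3-trans chroman, as an equal mixture of 13 and the enantiomeric (2R,3S)-chroman F1. Preparative HPLC on a polysaccharide chiral stationary phase separates the two, and the route is rejoined at 13.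

Step 9. Hydride abstraction may occur at C2, which is also benzylic and next to oxygen, instead of C4. The C4 cation may also lose the C3 proton to give a chromene, which would erase the C3 centre. The fallback sets out from 13. Benzylic acetoxylation with Pb(OAc)4 in benzene/AcOH, a known oxidation of alkoxyflavans in which acetate is always at hand to trap the C4 cation, should give the 4-acetoxyflavan F2. This readily ionised trialkoxybenzylic ester is then solvolysed in aqueous acetone at rt without base, which spares the aryl carbonate, and the route is rejoined at 14.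

Step 2. The condensation may be slow or incomplete because the aldehyde is present as its para-phenoxide, a poor electrophile, and material may degrade on long exposure to hydroxide. The fallback sets out from 3. Protection with MOMCl/iPr2NEt in CH2Cl2 gives 3-iodo-4-(methoxymethoxy)benzaldehyde F3. Claisen–Schmidt condensation of this with 2 (KOH, EtOH, rt) gives the MOM-protected chalcone F4. I2 (cat.) in DMSO at 130 °C gives the MOM-protected iodoflavone F5. HCl in MeOH/THF at 50 °C removes the acetal, and the route is rejoined at 5.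

Further compounds
F1 | step 8 | benzyl 2-[(2R,3S)-5,7-bis(benzyloxy)-2-(4-benzyloxyphenyl)-3,4-dihydro-2H-chromen-3-yl]-4-[5-(benzyloxy)-7-methoxy-4-oxo-4H-chromen-2-yl]phenyl carbonate (enantiomer of 13) | COc1cc(OCc2ccccc2)c2c(=O)cc(-c3ccc(OC(=O)OCc4ccccc4)c([C@@H]4Cc5c(OCc6ccccc6)cc(OCc6ccccc6)cc5O[C@H]4c4ccc(OCc5ccccc5)cc4)c3)oc2c1
F2 | step 9 | benzyl 2-[(2S,3R)-4-acetoxy-5,7-bis(benzyloxy)-2-(4-benzyloxyphenyl)-3,4-dihydro-2H-chromen-3-yl]-4-[5-(benzyloxy)-7-methoxy-4-oxo-4H-chromen-2-yl]phenyl carbonate, both C4 epimers | COc1cc(OCc2ccccc2)c2c(=O)cc(-c3ccc(OC(=O)OCc4ccccc4)c([C@H]4C(OC(C)=O)c5c(OCc6ccccc6)cc(OCc6ccccc6)cc5O[C@@H]4c4ccc(OCc5ccccc5)cc4)c3)oc2c1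
F3 | step 2 | 3-iodo-4-(methoxymethoxy)benzaldehyde | COCOc1ccc(C=O)cc1I
F4 | step 2 | (E)-1-[2-(benzyloxy)-6-hydroxy-4-methoxyphenyl]-3-[3-iodo-4-(methoxymethoxy)phenyl]prop-2-en-1-one | COCOc1ccc(/C=C/C(=O)c2c(O)cc(OC)cc2OCc2ccccc2)cc1I
F5 | step 2 | 5-(benzyloxy)-2-[3-iodo-4-(methoxymethoxy)phenyl]-7-methoxy-4H-chromen-4-one | COCOc1ccc(-c2cc(=O)c3c(OCc4ccccc4)cc(OC)cc3o2)cc1I
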